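**Plan**

1. Numbering used here: ring A (saturated) is C1(H)(CH3)–C2H2–C3H2–C4(H)(side chain), fused at C4a/C8a to aromatic ring B (C5–H, C6–CO2H, C7–OH, C8–OH). The side chain is C1′(H)(CH3)–C2′H2–C3′H2–C4′H2–C5′(H)(CH3)–C6′H2OH.
2. Retrosynthetic cuts, in order: C6–CO2H (aryllithium + CO2); C8a–C1 together with C2–C3 (one anionic cascade); C4–C1′ (SN2 of an arylacetonitrile anion on a secondary sulfonate); C4–C3 (aldehyde-to-nitrile homologation).
3. Enabling feature: O8 on C8 lies peri to the C1 methyl (O8–C8–C8a–C1–CH3), and C8a sits between C8 and C4a. The methyl carbon, C1 and C2 therefore enter as an O-allyl group on O8, C8a as C–Br, and C4=C3H2 as an α-substituted vinyl group on C4a, all on 2-bromoisovanillin.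
4. Forward order: ring B is bought. The cascade closes a temporary dihydrofuran ring (O8–CH2–C1–C8a), then ring A. The chain end is then oxidised and hydrogenated, C6 is carboxylated, and the dihydrofuran is opened and reduced to the C1 methyl with release of both phenols.
5. Stereochemistry: C1′ is bought as (R)-sulcatol and inverted in the SN2 step. C1 is set by (−)-sparteine in the cascade. C4 is relayed from C1 in the same operation (axial protonation of the benzylic lithium in the half-chair locked by the dihydrofuran). C5′ is set by Ru–BINAP hydrogenation.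

Key step: step 7

Remark (assumption): the sense of induction of the two ligand-controlled steps is taken from the closest models. For (−)-sparteine this is the cyclisation of N-allyl-2-lithioanilines to (R)-3-methylindolines; for (R)-BINAP it is the hydroxyl-directed face rule of (E)-allylic alcohols (geraniol with the (S)-ligand gives (R)-citronellol). (R)-Sulcatol 5 is taken as a commercial compound.

**Step 1**
Reactants: 1 2-bromo-3-hydroxy-4-methoxybenzaldehyde; 2 allyl bromide
Product: 3 3-(allyloxy)-2-bromo-4-methoxybenzaldehyde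
Conditions: K2CO3, DMF, 20 °C
Reagents that add atoms: none
Why: Williamson ether synthesis (SN2 of the phenoxide on allyl bromide) places the future C1, C2 and C1-methyl carbons on O8 next to the C8a bromide; no stereocenter is formed.

**Step 2**
Reactants: 3 3-(allyloxy)-2-bromo-4-methoxybenzaldehyde
Product: 4 [3-(allyloxy)-2-bromo-4-methoxyphenyl]acetonitrile
Conditions: TosMIC, KOt-Bu, DME, −35 °C; then MeOH, 65 °C
Reagents that add atoms: tosylmethyl isocyanide (TosMIC), [C-]#[N+]CS(=O)(=O)c1ccc(C)cc1
Why: van Leusen reductive cyanation should turn the aldehyde into the one-carbon-longer nitrile (aldehyde carbon becomes C4, nitrile carbon becomes C3) without touching the aryl bromide or the allyl ether; no stereocenter.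

**Step 3**
Reactants: 5 (R)-6-methylhept-5-en-2-ol
Product: 6 (R)-6-methylhept-5-en-2-yl 4-methylbenzenesulfonate
Conditions: TsCl, pyridine, CH2Cl2, 0 → 20 °C
Reagents that add atoms: p-toluenesulfonyl chloride, Cc1ccc(cc1)S(Cl)(=O)=O
Why: O-sulfonylation forms only the S–O bond, so the bought carbinol configuration is retained in the leaving group.

**Step 4**
Reactants: 4 [3-(allyloxy)-2-bromo-4-methoxyphenyl]acetonitrile; 6 (R)-6-methylhept-5-en-2-yl 4-methylbenzenesulfonate
Product: 8 (3S)-2-[3-(allyloxy)-2-bromo-4-methoxyphenyl]-3,7-dimethyloct-6-enenitrile, via sodium carbanion 7 (not isolated)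
Conditions: NaN(SiMe3)2, THF, −78 °C; then 6, DMPU, −78 → 25 °C
Reagents that add atoms: none
Why: SN2 alkylation of the arylacetonitrile carbanion by a secondary sulfonate proceeds with Walden inversion, so the (R)-sulfonate should give (S) at C1′; the new C4 center forms as a mixture that step 6 erases.

**Step 5**
Reactants: 8 (3S)-2-[3-(allyloxy)-2-bromo-4-methoxyphenyl]-3,7-dimethyloct-6-enenitrile
Product: 10 (3S)-2-[3-(allyloxy)-2-bromo-4-methoxyphenyl]-3,7-dimethyloct-6-en-1-ol, via aldehyde 9 (not isolated)
Conditions: i-Bu2AlH, toluene, −78 °C; aq. citric acid; then NaBH4, MeOH, 0 °C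
Reagents that add atoms: water, O
Why: partial nitrile reduction to the aldimine, hydrolysis and borohydride reduction give the primary alcohol (C3); C1′ is not α to the carbonyl and cannot epimerise, and the C4 mixture is irrelevant.

**Step 6**
Reactants: 10 (3S)-2-[3-(allyloxy)-2-bromo-4-methoxyphenyl]-3,7-dimethyloct-6-en-1-ol
Product: 12 3-(allyloxy)-2-bromo-4-methoxy-1-[(3S)-3,7-dimethylocta-1,6-dien-2-yl]benzene, via mesylate 11 (not isolated)
Conditions: MsCl, Et3N, THF, 0 °C; then KOt-Bu, 0 → 20 °C
Reagents that add atoms: none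
Why: mesylation followed by E2 elimination, in which the only β-hydrogen is the acidic benzylic C4–H, should give the single alkene C4=C3H2 and remove the C4 stereocenter.

**Step 7**
Reactants: 12 3-(allyloxy)-2-bromo-4-methoxy-1-[(3S)-3,7-dimethylocta-1,6-dien-2-yl]benzene
Product: 16 (2aR,5S)-8-methoxy-5-[(2S)-6-methylhept-5-en-2-yl]-2a,3,4,5-tetrahydro-2H-naphtho[1,8-bc]furan, via aryllithium 13 (not isolated), via lithiomethyl dihydrobenzofuran 14 (not isolated), via benzylic lithium 15 (not isolated)
Conditions: t-BuLi (2.0 equiv), pentane–Et2O (9:1), −78 °C; (−)-sparteine (2.2 equiv), −78 → −20 °C; MeOH, −78 °C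
Reagents that add atoms: none
Why: Proposed new method: Br–Li exchange gives aryllithium 13, whose sparteine-bound lithium adds syn across the allyl double bond in a 5-exo-trig closure (dihydrofuran ring, bond C8a–C1); the primary alkyllithium 14 then adds 6-endo-trig to the CH2 terminus of the neighbouring α-substituted styrene (ring A, bond C2–C3), since only that regiochemistry gives an aryl-stabilised lithium 15, which MeOH protonates. The closest known reactions are the sparteine-mediated enantioselective cyclisation of allyl 2-lithioaryl ethers and N-allyl-2-lithioanilines to 3-(lithiomethyl)dihydrobenzofurans and -indolines, and the carbolithiation of α-alkylstyrenes by alkyllithiums; the new element is their coupling in one flask across the peri positions. C1 is set by the chiral diamine on lithium (reagent control, sense as in the indoline model, independent of the remote C1′). C4 is set by substrate control: the fused dihydrofuran holds its CH2 pseudo-equatorial and the C1–H pseudo-axial, which fixes one half-chair of ring A, and protonation of the planar benzylic lithium along the pseudo-axial direction of that half-chair should put H on the face opposite to the C1–H, so the side chain ends trans to the future C1 methyl. The step needs exchange to outrun addition of t-BuLi to the styrene (exactly two equivalents at −78 °C), and it needs 14 to add to the styrene faster than it expels the aryloxide by 1,3-elimination; the methoxy group flanking the ether oxygen, as in the known ortho-substituted cases, should disfavour that elimination, and the styrene is held within bonding distance.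

**Step 8**
Reactants: 16 (2aR,5S)-8-methoxy-5-[(2S)-6-methylhept-5-en-2-yl]-2a,3,4,5-tetrahydro-2H-naphtho[1,8-bc]furan
Product: 17 (2E,6S)-6-[(2aR,5S)-8-methoxy-2a,3,4,5-tetrahydro-2H-naphtho[1,8-bc]furan-5-yl]-2-methylhept-2-en-1-ol
Conditions: SeO2 (0.3 equiv), t-BuOOH, CH2Cl2, 20 °C
Reagents that add atoms: tert-butyl hydroperoxide (oxygen relayed through SeO2), CC(C)(C)OO
Why: SeO2 allylic oxidation (ene reaction then 2,3-sigmatropic shift) hydroxylates the (E)-methyl group of the trisubstituted alkene and should give the (E)-allylic alcohol; no new stereocenter.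

**Step 9**
Reactants: 17 (2E,6S)-6-[(2aR,5S)-8-methoxy-2a,3,4,5-tetrahydro-2H-naphtho[1,8-bc]furan-5-yl]-2-methylhept-2-en-1-ol
Product: 18 (2R,6S)-6-[(2aR,5S)-8-methoxy-2a,3,4,5-tetrahydro-2H-naphtho[1,8-bc]furan-5-yl]-2-methylheptan-1-ol
Conditions: H2 (100 atm), Ru(OAc)2[(R)-BINAP] (1 mol %), MeOH, 25 °C
Reagents that add atoms: none
Why: hydroxyl-directed asymmetric hydrogenation of the (E)-allylic alcohol, in which the BINAP ligand selects the alkene face, should set C5′ as (R) under catalyst control, independent of the remote centers.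

**Step 10**
Reactants: 18 (2R,6S)-6-[(2aR,5S)-8-methoxy-2a,3,4,5-tetrahydro-2H-naphtho[1,8-bc]furan-5-yl]-2-methylheptan-1-ol
Product: 20 (2aR,5S)-5-[(2S,6R)-7-hydroxy-6-methylheptan-2-yl]-8-methoxy-2a,3,4,5-tetrahydro-2H-naphtho[1,8-bc]furan-7-carboxylic acid, via dilithio species 19 (not isolated)
Conditions: s-BuLi (2.3 equiv), TMEDA, THF, −78 °C; CO2; aq. HCl
Reagents that add atoms: carbon dioxide, O=C=O
Why: directed ortho-metalation, in which (after O-lithiation of the alcohol) the methoxy group directs s-BuLi to its only free ortho position C6, followed by carboxylation of the aryllithium; no stereocenter is touched.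

**Step 11**
Reactants: 20 (2aR,5S)-5-[(2S,6R)-7-hydroxy-6-methylheptan-2-yl]-8-methoxy-2a,3,4,5-tetrahydro-2H-naphtho[1,8-bc]furan-7-carboxylic acid
Product: 21 (5R,8S)-5-(bromomethyl)-3,4-dihydroxy-8-[(2S,6R)-7-hydroxy-6-methylheptan-2-yl]-5,6,7,8-tetrahydronaphthalene-2-carboxylic acid
Conditions: BBr3 (5 equiv), CH2Cl2, −78 → 20 °C; H2O
Reagents that add atoms: boron tribromide, BrB(Br)Br
Why: Lewis-acid ether cleavage, in which bromide attacks the alkyl carbon of each boron-bound aryl ether by SN2 (the methyl of the methyl ether and the primary CH2 of the dihydrofuran), should free the catechol and leave C1–CH2Br without touching C1.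

**Step 12**
Reactants: 21 (5R,8S)-5-(bromomethyl)-3,4-dihydroxy-8-[(2S,6R)-7-hydroxy-6-methylheptan-2-yl]-5,6,7,8-tetrahydronaphthalene-2-carboxylic acid
Product: 22 (5R,8S)-3,4-dihydroxy-8-[(2S,6R)-7-hydroxy-6-methylheptan-2-yl]-5-methyl-5,6,7,8-tetrahydronaphthalene-2-carboxylic acid
Conditions: Bu3SnH (0.5 M), AIBN, toluene, 80 °C
Reagents that add atoms: none
Why: radical-chain hydrodebromination turns CH2Br into the C1 methyl, with a high stannane concentration so that hydrogen transfer outruns 1,2-aryl migration of the primary radical; no stereocenter is affected.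

**Compound list**

1 | 2-bromo-3-hydroxy-4-methoxybenzaldehyde (2-bromoisovanillin) | O=Cc1ccc(OC)c(O)c1Br | starting material
2 | allyl bromide | C=CCBr | starting material
3 | 3-(allyloxy)-2-bromo-4-methoxybenzaldehyde | O=Cc1ccc(OC)c(OCC=C)c1Br | intermediate
4 | [3-(allyloxy)-2-bromo-4-methoxyphenyl]acetonitrile | N#CCc1ccc(OC)c(OCC=C)c1Br | intermediate
5 | (R)-6-methylhept-5-en-2-ol ((R)-sulcatol) | C[C@@H](O)CCC=C(C)C | starting material
6 | (R)-6-methylhept-5-en-2-yl 4-methylbenzenesulfonate | C[C@@H](OS(=O)(=O)c1ccc(C)cc1)CCC=C(C)C | intermediate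
7 | sodium carbanion of 4 (sodium cyano[3-(allyloxy)-2-bromo-4-methoxyphenyl]methanide) | [Na+].N#C[CH-]c1ccc(OC)c(OCC=C)c1Br | intermediate (not isolated)
8 | (3S)-2-[3-(allyloxy)-2-bromo-4-methoxyphenyl]-3,7-dimethyloct-6-enenitrile (both C2 epimers) | N#CC(c1ccc(OC)c(OCC=C)c1Br)[C@@H](C)CCC=C(C)C | intermediate
9 | (3S)-2-[3-(allyloxy)-2-bromo-4-methoxyphenyl]-3,7-dimethyloct-6-enal (both C2 epimers) | O=CC(c1ccc(OC)c(OCC=C)c1Br)[C@@H](C)CCC=C(C)C | intermediate (not isolated)
10 | (3S)-2-[3-(allyloxy)-2-bromo-4-methoxyphenyl]-3,7-dimethyloct-6-en-1-ol (both C2 epimers) | OCC(c1ccc(OC)c(OCC=C)c1Br)[C@@H](C)CCC=C(C)C | intermediate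
11 | methanesulfonate of 10 | CS(=O)(=O)OCC(c1ccc(OC)c(OCC=C)c1Br)[C@@H](C)CCC=C(C)C | intermediate (not isolated)
12 | 3-(allyloxy)-2-bromo-4-methoxy-1-[(3S)-3,7-dimethylocta-1,6-dien-2-yl]benzene | C=C(c1ccc(OC)c(OCC=C)c1Br)[C@@H](C)CCC=C(C)C | intermediate
13 | aryllithium from 12 (Li in place of Br) | C=C(c1ccc(OC)c(OCC=C)c1[Li])[C@@H](C)CCC=C(C)C | intermediate (not isolated)
14 | (3R)-3-(lithiomethyl)-7-methoxy-4-[(3S)-3,7-dimethylocta-1,6-dien-2-yl]-2,3-dihydro-1-benzofuran | C=C(c1ccc(OC)c2OC[C@H](C[Li])c12)[C@@H](C)CCC=C(C)C | intermediate (not isolated)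
15 | (2aR)-5-lithio-8-methoxy-5-[(2S)-6-methylhept-5-en-2-yl]-2a,3,4,5-tetrahydro-2H-naphtho[1,8-bc]furan (C5 configurationally labile) | [Li]C1(CC[C@H]2COc3c(OC)ccc1c23)[C@@H](C)CCC=C(C)C | intermediate (not isolated)
16 | (2aR,5S)-8-methoxy-5-[(2S)-6-methylhept-5-en-2-yl]-2a,3,4,5-tetrahydro-2H-naphtho[1,8-bc]furan | CC(C)=CCC[C@H](C)[C@@H]1CC[C@H]2COc3c(OC)ccc1c23 | intermediate
17 | (2E,6S)-6-[(2aR,5S)-8-methoxy-2a,3,4,5-tetrahydro-2H-naphtho[1,8-bc]furan-5-yl]-2-methylhept-2-en-1-ol | OC/C(C)=C/CC[C@H](C)[C@@H]1CC[C@H]2COc3c(OC)ccc1c23 | intermediate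
18 | (2R,6S)-6-[(2aR,5S)-8-methoxy-2a,3,4,5-tetrahydro-2H-naphtho[1,8-bc]furan-5-yl]-2-methylheptan-1-ol | OC[C@H](C)CCC[C@H](C)[C@@H]1CC[C@H]2COc3c(OC)ccc1c23 | intermediate
19 | dilithio derivative of 18 (lithium alkoxide; Li at C7 of the tricycle, ortho to OMe) | [Li]OC[C@H](C)CCC[C@H](C)[C@@H]1CC[C@H]2COc3c(OC)c([Li])cc1c23 | intermediate (not isolated)
20 | (2aR,5S)-5-[(2S,6R)-7-hydroxy-6-methylheptan-2-yl]-8-methoxy-2a,3,4,5-tetrahydro-2H-naphtho[1,8-bc]furan-7-carboxylic acid | OC[C@H](C)CCC[C@H](C)[C@@H]1CC[C@H]2COc3c(OC)c(C(=O)O)cc1c23 | intermediate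
21 | (5R,8S)-5-(bromomethyl)-3,4-dihydroxy-8-[(2S,6R)-7-hydroxy-6-methylheptan-2-yl]-5,6,7,8-tetrahydronaphthalene-2-carboxylic acid | OC[C@H](C)CCC[C@H](C)[C@@H]1CC[C@@H](CBr)c2c1cc(C(=O)O)c(O)c2O | intermediate
22 | (5R,8S)-3,4-dihydroxy-8-[(2S,6R)-7-hydroxy-6-methylheptan-2-yl]-5-methyl-5,6,7,8-tetrahydronaphthalene-2-carboxylic acid | C[C@@H](CO)CCC[C@H](C)[C@@H]1CC[C@@H](C)c2c1cc(C(=O)O)c(O)c2O | target

**Step count and risks**

Total number of steps: 12. Longest linear sequence: 11 steps (steps 1, 2 and 4–12 from compound 1); step 3 is a one-step side branch.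

Steps most likely to fail:

1. Step 7 (Proposed new method). The lithiomethyl intermediate may be lost by 1,3-elimination with opening of the dihydrofuran before it adds to the styrene; t-BuLi may add to the styrene; and protonation of the benzylic lithium may show poor facial selectivity. Fallback, setting out from 12 and returning at 16: the exchange and the sparteine-mediated 5-exo carbolithiation are run as before, but the lithiomethyl intermediate 14 is trapped at −78 °C with I2 to give (3R)-3-(iodomethyl)-7-methoxy-4-[(3S)-3,7-dimethylocta-1,6-dien-2-yl]-2,3-dihydro-1-benzofuran F1. Bu3SnH/AIBN (slow addition, benzene, 80 °C) should then close ring A by 6-endo radical addition to the styrene terminus, with hydrogen-atom transfer to the tertiary benzylic radical on the same pseudo-axial face, giving 16. The two bonds are then made in two known operations instead of one.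

2. Step 4. E2 elimination of the secondary sulfonate may outrun SN2 at the hindered carbanion, and ionisation of the sulfonate would erode the configuration at C1′. Fallback, setting out from 3 and returning at 12: EtMgBr gives 1-[3-(allyloxy)-2-bromo-4-methoxyphenyl]propan-1-ol F2, and Dess–Martin oxidation gives 1-[3-(allyloxy)-2-bromo-4-methoxyphenyl]propan-1-one F3. Condensation with SAMP gives the SAMP hydrazone of the propiophenone F4. LiN(i-Pr)2 and then 5-bromo-2-methylpent-2-ene give the α-alkylated SAMP hydrazone F5, with C1′ set by the auxiliary (antipode of the auxiliary chosen to give 2S). Two-phase oxalic acid cleavage gives (2S)-1-[3-(allyloxy)-2-bromo-4-methoxyphenyl]-2,6-dimethylhept-5-en-1-one F6, and Takai–Lombardo methylenation (Zn, CH2Br2, TiCl4) gives 12.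

3. Step 11. Cleavage of the cyclic ether may be incomplete, the primary alcohol may be converted into a bromide, and the bromomethyl group may re-close onto the phenol during work-up. Fallback, setting out from 20 and returning at 22: AlCl3/EtSH (hard acid with a soft sulfur nucleophile) should remove the methyl group and open the dihydrofuran by thiol attack at its CH2, giving (5R,8S)-5-[(ethylsulfanyl)methyl]-3,4-dihydroxy-8-[(2S,6R)-7-hydroxy-6-methylheptan-2-yl]-5,6,7,8-tetrahydronaphthalene-2-carboxylic acid F7. This compound carries no alkyl halide; Raney Ni in EtOH then desulfurises the CH2–S bond to the C1 methyl and gives 22 directly.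

**Further compounds**

F1 | step 7 | (3R)-3-(iodomethyl)-7-methoxy-4-[(3S)-3,7-dimethylocta-1,6-dien-2-yl]-2,3-dihydro-1-benzofuran | C=C(c1ccc(OC)c2OC[C@H](CI)c12)[C@@H](C)CCC=C(C)C
F2 | step 4 | 1-[3-(allyloxy)-2-bromo-4-methoxyphenyl]propan-1-ol (racemic) | CCC(O)c1ccc(OC)c(OCC=C)c1Br
F3 | step 4 | 1-[3-(allyloxy)-2-bromo-4-methoxyphenyl]propan-1-one | CCC(=O)c1ccc(OC)c(OCC=C)c1Br
F4 | step 4 | SAMP hydrazone of F3 | CCC(=NN1CCC[C@H]1COC)c1ccc(OC)c(OCC=C)c1Br
F5 | step 4 | SAMP hydrazone of (2S)-1-[3-(allyloxy)-2-bromo-4-methoxyphenyl]-2,6-dimethylhept-5-en-1-one | CC(C)=CCC[C@H](C)C(=NN1CCC[C@H]1COC)c1ccc(OC)c(OCC=C)c1Br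
F6 | step 4 | (2S)-1-[3-(allyloxy)-2-bromo-4-methoxyphenyl]-2,6-dimethylhept-5-en-1-one | CC(C)=CCC[C@H](C)C(=O)c1ccc(OC)c(OCC=C)c1Br
F7 | step 11 | (5R,8S)-5-[(ethylsulfanyl)methyl]-3,4-dihydroxy-8-[(2S,6R)-7-hydroxy-6-methylheptan-2-yl]-5,6,7,8-tetrahydronaphthalene-2-carboxylic acid | OC[C@H](C)CCC[C@H](C)[C@@H]1CC[C@@H](CSCC)c2c1cc(C(=O)O)c(O)c2O
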